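The vessel was closed, stirred and isothermal, and I wanted its contents at 15 h.

| setting | oak | birch | ash | flask |
|---|---|---|---|---|
| starting material | 0.020 M | 0.020 M | 0.010 M | 0.020 M |
| partner | 1.05 equiv | 1.05 equiv | 1.05 equiv | 1.05 equiv |
| base | 0.010 equiv | 0.040 equiv | 0.020 equiv | 0.0200 equiv |
| scavenger | 0.50 equiv | 0.50 equiv | 0.50 equiv | 0.500 equiv |
| remark | run made earlier | run made earlier | run made earlier |  |
| time |  |  |  | 15 h |

| run | time / h | product / % | starting material / % |
|---|---|---|---|
| oak | 1.00 | 9.3 | 91.1 |
| oak | 3.00 | 20.7 | 77.8 |
| oak | 6.00 | 36.5 | 64.0 |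
| oak | 8.00 | 42.6 | 57.5 |
| oak | 12.0 | 54.0 | 46.5 |
| birch | 1.00 | 8.1 | 91.8 |
| birch | 2.00 | 15.0 | 84.4 |
| birch | 3.00 | 22.3 | 78.6 |
| birch | 6.00 | 36.5 | 64.0 |
| birch | 12.0 | 53.4 | 45.8 |
| ash | 2.50 | 10.1 | 90.1 |
| ash | 5.00 | 18.5 | 82.0 |
| ash | 8.00 | 26.2 | 72.9 |
| ash | 10.0 | 31.2 | 68.2 |
| ash | 12.0 | 35.3 | 64.8 |

(readings scatter by 0.5 percentage points)

* concentration of product at 15 h, in M
* concentration of starting material at 15 h, in M



I began with the main step, starting material plus partner to product, at a nearly matched charge. The fraction of starting material left is then clock over clock plus time, and the averaged last oak and birch readings gave a clock of 10.3 h. Ash, at 0.010 M, read 22.1 h, twice that, as a step first order in each reagent requires. So the flask, charged like oak at 0.020 M, kept 40.7%.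

Next I added the base: oak, at 0.010 equiv, read 10.4 h and birch, at 0.040 equiv, read 10.1 h, a gap within the scatter, so the clock stood. Then I added the scavenger, charged at 0.500 equiv: oak had passed 54.0% product, yet its reading at 6.00 h gave 10.7 h, showing no break. I therefore committed to 0.00813 M starting material and 0.0119 M product.

The forecast gave 0.0118 M product and 0.0082 M starting material, with the caution that “a late stall can't be excluded”.

The flask gave 0.0120 M product and 0.00803 M starting material.

    starting material + partner + released group → product + 2 released group (k = 1600 M⁻² h⁻¹)
    starting material + partner → product + released group (k = 4.20 M⁻¹ h⁻¹)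
    base + released group ⇌ salt, settled at all times (K = 3.70 × 10⁵ M⁻¹)
    partner + released group ⇌ idle adduct, settled at all times (K = 100 M⁻¹)
    scavenger + released group → scavenged by-product (k = 960 M⁻¹ h⁻¹)

In this flask, starting material went through the step without released group 13 times as fast as through the step with it at 4.38 h. Up to 15 h the first step turned over 54.7% of the charge and the second 5.14%. The result reads a clock of 10.1 h, against my 10.3 h. A neighbouring flask with 4.20 equiv of partner has a charge ratio of 4.20, and its partner falls as it is used, so I put the clock into the second-order law for unequal charges, with partner falling as starting material does: 0.723% should remain at 15 h; that flask held 0.46%.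

All runs are calculated for substances that don't exist, noise included.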